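**Retrosynthetic overview**
- The target is an acyclic (S)-α-hydroxy-dihydrochalcone; the last step is a global acid deprotection (3 × MOM, 1 × TBS).
- Key disconnection: the aryl–C(=O) bond, formed late by adding a diprenylated aryllithium (ring A) to an (S)-α-silyloxy Weinreb amide (C3 chain + ring B).
- Ring A fragment: resorcinol bis-MOM ether, three successive directed ortho-metalations (prenyl, prenyl, iodine).
- Ring B fragment: Cu-catalysed opening of methyl (S)-glycidate by the Grignard reagent of MOM-protected 4-bromophenol; this supplies the only stereocentre, whose C–O bond is never broken.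
- No rings are formed; both benzene rings are purchased (resorcinol, 4-bromophenol).

Assumption: the stereocentre in the SMILES is read as (S), and resorcinol, prenyl bromide, 4-bromophenol and methyl (S)-glycidate are taken as commercial.

**Fragment A (ring A)**

Step 1
Reactants: 1 resorcinol
Product: 2 1,3-bis(methoxymethoxy)benzene
Conditions: MOMCl (2.5 equiv), i-Pr2NEt, CH2Cl2, 0 °C → rt
Reagents that add atoms: chloromethyl methyl ether (MOMCl), COCCl
Why: Williamson-type O-alkylation of both phenols installs MOM ethers that serve as protecting groups and as ortho-directing groups for the next three steps.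

Step 2
Reactants: 2 1,3-bis(methoxymethoxy)benzene; 3 prenyl bromide
Product: 4 1,3-bis(methoxymethoxy)-2-(3-methylbut-2-en-1-yl)benzene
Conditions: n-BuLi, THF, 0 °C → rt; then CuI (cat.), 3, −78 °C → rt
Reagents that add atoms: none beyond reactant 3
Why: Directed ortho-metalation occurs at C2, doubly activated between the two OMOM groups, and the Cu-mediated SN2 alkylation of the aryl anion gives the linear prenyl group.

Step 3
Reactants: 4 1,3-bis(methoxymethoxy)-2-(3-methylbut-2-en-1-yl)benzene; 3 prenyl bromide
Product: 5 1,3-bis(methoxymethoxy)-2,4-bis(3-methylbut-2-en-1-yl)benzene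
Conditions: n-BuLi, TMEDA, THF, −20 → 0 °C; then CuI (cat.), 3, −78 °C → rt
Reagents that add atoms: none beyond reactant 3
Why: A second directed ortho-metalation at C4 (C4 and C6 are equivalent, each ortho to one OMOM) followed by Cu-mediated prenylation.

Step 4
Reactants: 5 1,3-bis(methoxymethoxy)-2,4-bis(3-methylbut-2-en-1-yl)benzene
Product: 6 1-iodo-2,4-bis(methoxymethoxy)-3,5-bis(3-methylbut-2-en-1-yl)benzene
Conditions: n-BuLi, TMEDA, THF, −20 → 0 °C; then I2, THF, −78 °C; aq Na2S2O3
Reagents that add atoms: iodine, II
Why: The only remaining ring C–H ortho to an OMOM group (C6) is lithiated by directed ortho-metalation and trapped with iodine, giving a purifiable, regiodefined handle for clean I/Li exchange in the coupling.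

**Fragment B (C3 chain + ring B)**

Step 5
Reactants: 7 4-bromophenol
Product: 8 1-bromo-4-(methoxymethoxy)benzene
Conditions: MOMCl, i-Pr2NEt, CH2Cl2, 0 °C → rt
Reagents that add atoms: chloromethyl methyl ether (MOMCl), COCCl
Why: O-alkylation masks the acidic phenol so that a Grignard reagent can be formed.

Step 6
Reactants: 8 1-bromo-4-(methoxymethoxy)benzene; 9 methyl (S)-glycidate
Product: 10 methyl (S)-2-hydroxy-3-[4-(methoxymethoxy)phenyl]propanoate
Conditions: Mg, THF (to ArMgBr, 1.4 equiv); then CuI (10 mol %), 9, THF, −40 → −20 °C; aq NH4Cl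
Reagents that add atoms: none beyond reactants
Why: Cu-catalysed SN2 epoxide opening by the aryl Grignard occurs at the unsubstituted C3 faster than ester addition at low temperature; the C2–O bond is untouched, so the (S) centre of the glycidate is carried over unchanged.

Step 7
Reactants: 10 methyl (S)-2-hydroxy-3-[4-(methoxymethoxy)phenyl]propanoate
Product: 11 methyl (S)-2-[(tert-butyldimethylsilyl)oxy]-3-[4-(methoxymethoxy)phenyl]propanoate
Conditions: TBSCl, imidazole, DMF, rt
Reagents that add atoms: tert-butyldimethylsilyl chloride (TBSCl), CC(C)(C)[Si](C)(C)Cl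
Why: Silylation of the secondary alcohol under mild, non-epimerising conditions prevents alkoxide formation in the organometallic steps.

Step 8
Reactants: 11 methyl (S)-2-[(tert-butyldimethylsilyl)oxy]-3-[4-(methoxymethoxy)phenyl]propanoate
Product: 12 (S)-2-[(tert-butyldimethylsilyl)oxy]-N-methoxy-3-[4-(methoxymethoxy)phenyl]-N-methylpropanamide
Conditions: MeNH(OMe)·HCl, i-PrMgCl, THF, −20 → 0 °C
Reagents that add atoms: N,O-dimethylhydroxylamine hydrochloride, CNOC.Cl
Why: Direct ester aminolysis by the magnesium amide gives the Weinreb amide at low temperature, where α-silyloxy esters do not epimerise.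

**Coupling and endgame**

Step 9
Reactants: 6 1-iodo-2,4-bis(methoxymethoxy)-3,5-bis(3-methylbut-2-en-1-yl)benzene; 12 (S)-2-[(tert-butyldimethylsilyl)oxy]-N-methoxy-3-[4-(methoxymethoxy)phenyl]-N-methylpropanamide
Product: 13 (S)-1-[2,4-bis(methoxymethoxy)-3,5-bis(3-methylbut-2-en-1-yl)phenyl]-2-[(tert-butyldimethylsilyl)oxy]-3-[4-(methoxymethoxy)phenyl]propan-1-one
Conditions: 6 (1.2 equiv), t-BuLi (2.4 equiv), THF, −78 °C; then 12 (1.0 equiv), −78 → −40 °C; aq NH4Cl at −40 °C
Reagents that add atoms: none beyond reactants
Why: Iodine–lithium exchange gives the aryllithium, and Weinreb ketone synthesis stops at the stable chelated tetrahedral intermediate, so the ketone is released only on the cold quench and the α-silyloxy stereocentre is not enolised.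

Step 10
Reactants: 13 the protected ketone from step 9
Product: 14 Lespeflorin C6, (S)-1-[2,4-dihydroxy-3,5-bis(3-methylbut-2-en-1-yl)phenyl]-2-hydroxy-3-(4-hydroxyphenyl)propan-1-one
Conditions: 3 M aq HCl, MeOH–THF, rt (→ 35 °C if needed), stopped at full conversion
Reagents that add atoms: none
Why: Acid-catalysed acetal hydrolysis removes the three phenolic MOM ethers and acidic methanolysis removes the secondary TBS ether; the conditions are kept mild to spare the prenyl groups and the α-ketol stereocentre.

**Compound list**
1 | resorcinol (benzene-1,3-diol) | Oc1cccc(O)c1 | starting material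
2 | 1,3-bis(methoxymethoxy)benzene | COCOc1cccc(OCOC)c1 | intermediate
3 | prenyl bromide (1-bromo-3-methylbut-2-ene) | CC(C)=CCBr | starting material
4 | 1,3-bis(methoxymethoxy)-2-(3-methylbut-2-en-1-yl)benzene | COCOc1cccc(OCOC)c1CC=C(C)C | intermediate
5 | 1,3-bis(methoxymethoxy)-2,4-bis(3-methylbut-2-en-1-yl)benzene | COCOc1ccc(CC=C(C)C)c(OCOC)c1CC=C(C)C | intermediate
6 | 1-iodo-2,4-bis(methoxymethoxy)-3,5-bis(3-methylbut-2-en-1-yl)benzene | COCOc1c(I)cc(CC=C(C)C)c(OCOC)c1CC=C(C)C | intermediate
7 | 4-bromophenol | Oc1ccc(Br)cc1 | starting material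
8 | 1-bromo-4-(methoxymethoxy)benzene | COCOc1ccc(Br)cc1 | intermediate
9 | methyl (S)-glycidate (methyl (2S)-oxirane-2-carboxylate) | COC(=O)[C@@H]1CO1 | starting material
10 | methyl (S)-2-hydroxy-3-[4-(methoxymethoxy)phenyl]propanoate | COC(=O)[C@@H](O)Cc1ccc(OCOC)cc1 | intermediate
11 | methyl (S)-2-[(tert-butyldimethylsilyl)oxy]-3-[4-(methoxymethoxy)phenyl]propanoate | COC(=O)[C@@H](O[Si](C)(C)C(C)(C)C)Cc1ccc(OCOC)cc1 | intermediate
12 | (S)-2-[(tert-butyldimethylsilyl)oxy]-N-methoxy-3-[4-(methoxymethoxy)phenyl]-N-methylpropanamide | CON(C)C(=O)[C@@H](O[Si](C)(C)C(C)(C)C)Cc1ccc(OCOC)cc1 | intermediate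
13 | (S)-1-[2,4-bis(methoxymethoxy)-3,5-bis(3-methylbut-2-en-1-yl)phenyl]-2-[(tert-butyldimethylsilyl)oxy]-3-[4-(methoxymethoxy)phenyl]propan-1-one | CC(C)=CCc1cc(C(=O)[C@@H](O[Si](C)(C)C(C)(C)C)Cc2ccc(OCOC)cc2)c(OCOC)c(CC=C(C)C)c1OCOC | intermediate
14 | Lespeflorin C6, (S)-1-[2,4-dihydroxy-3,5-bis(3-methylbut-2-en-1-yl)phenyl]-2-hydroxy-3-(4-hydroxyphenyl)propan-1-one | CC(C)=CCc1cc(C(=O)[C@@H](O)Cc2ccc(O)cc2)c(O)c(CC=C(C)C)c1O | target

**Totals**
- Total step count: 10.
- Longest linear sequence: 6 steps (steps 5–8, 9, 10; the ring A branch, steps 1–4, 9, 10, is also 6).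

**Three steps most likely to fail, with fallbacks**
1. Step 4 (and to a lesser extent step 3): ring lithiation may lose to lateral deprotonation of the benzylic/allylic prenyl CH2. Fallback: put the halogens on before any prenyl group. Tribrominate resorcinol (Br2), MOM-protect, then run two sequential Br/Mg exchange and Cu-catalysed prenylations (C2, then C4), leaving the C6 bromide as the coupling handle. No C–H lithiation of a prenylated arene is then needed.
2. Step 9: the hindered, electron-rich aryllithium may act as a base towards the Weinreb amide, giving recovered amide, loss of ee or N–OMe cleavage. Fallback: reduce ester 11 to the (S)-α-silyloxy aldehyde (DIBAL-H, −78 °C), add the aryllithium to this more electrophilic partner, and oxidise the resulting carbinol to ketone 13 with Dess–Martin periodinane. The new carbinol centre is destroyed in the oxidation, so its configuration does not matter.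
3. Step 10: Brønsted acid can cyclise the ortho-prenyl phenols to 2,2-dimethylchromans, add HCl or MeOH across the prenyl alkenes, or slowly racemise the α-ketol. Fallback: rebuild both fragments with a milder protecting-group set: 1-ethoxyethyl acetals on the phenols (which still direct ortho-lithiation) and TES on the carbinol. The endgame then needs only PPTS/MeOH at rt.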